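**Assumption:** the tetronic acid of variabilin is presumed to arise in nature by enol-lactonisation (C24 carboxyl onto the C21 enol oxygen) of an open-chain, oxidised C21–C25 terminus of a polyprenyl chain whose Δ17 olefin has been reduced; isomerically pure (2E,6E)-farnesyl acetate is bought.

Position numbers follow variabilin: furan C1–C4, chain C5–C20 (methyls C9, C14, C19), tetronic acid C21–C24, ring methyl C25.

## Retrosynthetic overview

1. Variabilin ⇒ open-chain 2-methyl-3,4-dioxo ester (C21–O–C24 enol-lactonisation, the only ring-forming event, done last) ⇒ C20–C21 acylation of a C1–C20 Grignard reagent by the enolate of diethyl oxalpropionate (C21–C25 at final oxidation level).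
2. C1–C20 bromide ⇒ (S)-2-methyl alcohol ⇒ Ru–BINAP hydrogenation of an (E)-allylic alcohol (sets C18; the chemical counterpart of the Δ17 reduction).
3. Allylic alcohol ⇒ C5–C6 Cu-catalysed coupling of 3-furylmethylmagnesium chloride with 12-hydroxyfarnesyl acetate ⇐ terminal SeO2 oxidation of (2E,6E)-farnesyl acetate (C6–C20, both E-olefins already in place).
4. Ring order: the furan enters ready-made from 3-furanmethanol; the tetronic acid is built last from the acyclic oxidised terminus.

## Route

**Step 1**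
Reactants: 1 3-furanmethanol
Product: 3 3-(chloromethyl)furan, via furan-3-ylmethyl methanesulfonate 2 (not isolated)
Conditions: MsCl, s-collidine, LiCl, DMF, 0 °C; used cold and at once
Reagents that add atoms: lithium chloride, [Li+].[Cl-] (Cl of 3); methanesulfonyl chloride, CS(=O)(=O)Cl (held only in intermediate 2)
Why: Collington–Meyers chlorination, in which the primary mesylate formed in situ is displaced by chloride (SN2) under buffered, non-acidic conditions that spare the furan; no stereocentre is involved.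

**Step 2**
Reactants: 4 (2E,6E)-farnesyl acetate
Product: 5 (2E,6E,10E)-12-hydroxy-3,7,11-trimethyldodeca-2,6,10-trien-1-yl acetate
Conditions: SeO2 (cat.), t-BuOOH (70% aq.), salicylic acid (cat.), CH2Cl2, 0 °C → rt
Reagents that add atoms: tert-butyl hydroperoxide, CC(C)(C)OO (source of the new oxygen, relayed through catalytic selenium dioxide, O=[Se]=O)
Why: Sharpless SeO2/t-BuOOH allylic oxidation (ene reaction then [2,3]-shift) hydroxylates selectively the (E)-methyl group of the terminal, most accessible trisubstituted olefin of farnesyl esters and gives the 10E allylic alcohol (future C20–OH).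

**Step 3**
Reactants: 3 3-(chloromethyl)furan; 5 (2E,6E,10E)-12-hydroxy-3,7,11-trimethyldodeca-2,6,10-trien-1-yl acetate
Product: 7 (2E,6E,10E)-13-(furan-3-yl)-2,6,10-trimethyltrideca-2,6,10-trien-1-ol, via (furan-3-ylmethyl)magnesium chloride 6 (not isolated)
Conditions: 3, Mg, THF, rt; then 5 (0.4 equiv), Li2CuCl4 (5 mol %), THF, −20 → 0 °C; aq. NH4Cl
Reagents that add atoms: magnesium, [Mg] (held only in intermediate 6; no reagent atoms remain in 7)
Why: Fouquet–Schlosser/Tanis-type Cu-catalysed Grignard–allylic acetate coupling, in which one equivalent of 6 is spent on the free hydroxyl and the cuprate then displaces the primary allylic acetate at the α-carbon (SN2) with retention of the 2E geometry, forming C5–C6.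

**Step 4**
Reactants: 7 (2E,6E,10E)-13-(furan-3-yl)-2,6,10-trimethyltrideca-2,6,10-trien-1-ol
Product: 8 (2S,6E,10E)-13-(furan-3-yl)-2,6,10-trimethyltrideca-6,10-dien-1-ol
Conditions: H2 (100 atm), Ru(OAc)2[(S)-BINAP] (1 mol %), MeOH, 25 °C
Reagents that add atoms: none
Why: Noyori hydroxyl-directed asymmetric hydrogenation reduces only the allylic-alcohol olefin (the remote trisubstituted olefins and the furan do not bind) and sets C18 as S by ligand-controlled face-selective H2 delivery to the (E)-2-methyl-2-en-1-ol; (S)-BINAP is assigned by analogy with the geraniol quadrant model, so sense and ee must be confirmed on 8 by Mosher analysis and the (R)-ligand used if the sense is opposite.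

**Step 5**
Reactants: 8 (2S,6E,10E)-13-(furan-3-yl)-2,6,10-trimethyltrideca-6,10-dien-1-ol
Product: 10 3-[(3E,7E,12S)-13-bromo-4,8,12-trimethyltrideca-3,7-dien-1-yl]furan, via alkoxytriphenylphosphonium bromide 9 (not isolated)
Conditions: CBr4, PPh3, CH2Cl2, 0 °C
Reagents that add atoms: carbon tetrabromide, BrC(Br)(Br)Br (Br of 10); triphenylphosphine, c1ccc(cc1)P(c1ccccc1)c1ccccc1 (held only in intermediate 9)
Why: Appel bromination, an SN2 displacement of the alkoxyphosphonium group by bromide at the primary carbon next to C18 under neutral conditions, so the stereocentre, olefins and furan are untouched.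

**Step 6**
Reactants: 10 3-[(3E,7E,12S)-13-bromo-4,8,12-trimethyltrideca-3,7-dien-1-yl]furan; 11 diethyl oxalpropionate (diethyl 2-methyl-3-oxobutanedioate)
Product: 15 variabilin [(5Z)-5-[(2S,6E,10E)-13-(furan-3-yl)-2,6,10-trimethyltrideca-6,10-dien-1-ylidene]-4-hydroxy-3-methylfuran-2(5H)-one], via C20 Grignard reagent 12 (not isolated), via sodium enolate of diethyl oxalpropionate 13 (not isolated), via acyclic 3,4-dioxo ester 14 (not isolated)
Conditions: 10, Mg, THF, 45 °C; add to 13 [11 (2 equiv), NaH, THF, 0 °C] at −30 → 0 °C; then EtOH, DBU, 50 °C; 1 M HCl, 0 °C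
Reagents that add atoms: magnesium, [Mg] (held only in 12); sodium hydride, [Na+].[H-] (Na held only in 13); no reagent atoms remain in 15
Why: Proposed new method: the Grignard reagent acylates the only electrophilic carbonyl of the enolate (the C21 ester; the C24 ester is deactivated as a vinylogous carbonate anion, and the chelated dianionic tetrahedral adduct cannot collapse and over-add, as in α-keto ester syntheses from oxalates), and the released 2-methyl-3,4-dioxo ester then closes under DBU by attack of the C21 enolate oxygen on the C24 ester (5-exo-trig enol-lactonisation driven by formation of the stable tetronate anion; closest known types are the Harris cyclisation of 3,5-dioxo esters to 4-hydroxy-2-pyrones and the cyclodehydration of cis-β-acylacrylic acids to ylidenebutenolides), giving the thermodynamically preferred 20Z-ylidene while the non-enolisable C18 centre is not touched.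

## Compound list

1 | 3-furanmethanol | OCc1ccoc1 | starting material
2 | furan-3-ylmethyl methanesulfonate | CS(=O)(=O)OCc1ccoc1 | intermediate
3 | 3-(chloromethyl)furan | ClCc1ccoc1 | intermediate
4 | (2E,6E)-farnesyl acetate [(2E,6E)-3,7,11-trimethyldodeca-2,6,10-trien-1-yl acetate] | CC(C)=CCC/C(C)=C/CC/C(C)=C/COC(C)=O | starting material
5 | (2E,6E,10E)-12-hydroxy-3,7,11-trimethyldodeca-2,6,10-trien-1-yl acetate | OC/C(C)=C/CC/C(C)=C/CC/C(C)=C/COC(C)=O | intermediate
6 | (furan-3-ylmethyl)magnesium chloride | Cl[Mg]Cc1ccoc1 | intermediate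
7 | (2E,6E,10E)-13-(furan-3-yl)-2,6,10-trimethyltrideca-2,6,10-trien-1-ol | OC/C(C)=C/CC/C(C)=C/CC/C(C)=C/CCc1ccoc1 | intermediate
8 | (2S,6E,10E)-13-(furan-3-yl)-2,6,10-trimethyltrideca-6,10-dien-1-ol | OC[C@@H](C)CCC/C(C)=C/CC/C(C)=C/CCc1ccoc1 | intermediate
9 | [(2S,6E,10E)-13-(furan-3-yl)-2,6,10-trimethyltrideca-6,10-dien-1-yl]oxytriphenylphosphonium bromide | [Br-].c1ccc(cc1)[P+](c1ccccc1)(c1ccccc1)OC[C@@H](C)CCC/C(C)=C/CC/C(C)=C/CCc1ccoc1 | intermediate
10 | 3-[(3E,7E,12S)-13-bromo-4,8,12-trimethyltrideca-3,7-dien-1-yl]furan | BrC[C@@H](C)CCC/C(C)=C/CC/C(C)=C/CCc1ccoc1 | intermediate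
11 | diethyl oxalpropionate (diethyl 2-methyl-3-oxobutanedioate) | CCOC(=O)C(=O)C(C)C(=O)OCC | starting material
12 | [(2S,6E,10E)-13-(furan-3-yl)-2,6,10-trimethyltrideca-6,10-dien-1-yl]magnesium bromide | Br[Mg]C[C@@H](C)CCC/C(C)=C/CC/C(C)=C/CCc1ccoc1 | intermediate
13 | sodium enolate of diethyl oxalpropionate (sodium 1,4-diethoxy-3-methyl-1,4-dioxobut-2-en-2-olate) | [Na+].CCOC(=O)C([O-])=C(C)C(=O)OCC | intermediate
14 | ethyl (6S,10E,14E)-17-(furan-3-yl)-2,6,10,14-tetramethyl-3,4-dioxoheptadeca-10,14-dienoate (C2 epimers and enol tautomers) | CCOC(=O)C(C)C(=O)C(=O)C[C@@H](C)CCC/C(C)=C/CC/C(C)=C/CCc1ccoc1 | intermediate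
15 | variabilin, (5Z)-5-[(2S,6E,10E)-13-(furan-3-yl)-2,6,10-trimethyltrideca-6,10-dien-1-ylidene]-4-hydroxy-3-methylfuran-2(5H)-one | CC1=C(O)/C(=C/[C@@H](C)CCC/C(C)=C/CC/C(C)=C/CCc2ccoc2)OC1=O | target

## Totals and risks

Total step count: 6. Longest linear sequence: 5 steps (4 → 5 → 7 → 8 → 10 → 15).

**Most likely to fail, in order:**

**Step 6 (acylation/enol-lactonisation cascade).** Risks are slow addition to the ester of an anionic enolate, over-addition once the adduct collapses, and incomplete ring closure. The fallback sets out from 8 and comes back at 15, bringing the ring in preformed. Alcohol 8 is oxidised (Dess–Martin periodinane, NaHCO3, CH2Cl2, 0 °C) to (2S,6E,10E)-13-(furan-3-yl)-2,6,10-trimethyltrideca-6,10-dienal F1, which is used at once to limit epimerisation. F1 is added at −78 °C to the C5-lithio derivative of 4-methoxy-3-methylfuran-2(5H)-one (LDA, THF) to give the aldol adduct 5-[(2S,6E,10E)-13-(furan-3-yl)-1-hydroxy-2,6,10-trimethyltrideca-6,10-dien-1-yl]-4-methoxy-3-methylfuran-2(5H)-one F2. MsCl/Et3N converts this into its C20 methanesulfonate F3, and DBU eliminates it to (Z)-O-methylvariabilin F4. LiCl in DMSO (or n-PrSLi) removes the O-methyl group and gives 15.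

**Step 4 (asymmetric hydrogenation).** The 2-methyl-2-en-1-ol class is less well documented with Ru–BINAP than geraniol-type substrates, so ee and facial sense are uncertain. The fallback sets out from 7 and comes back at 8, moving the hydrogenation to the better-precedented α-methyl-α,β-unsaturated acid class. Alcohol 7 is oxidised with MnO2 to (2E,6E,10E)-13-(furan-3-yl)-2,6,10-trimethyltrideca-2,6,10-trienal F5. Ag2O (AgNO3, NaOH, aq. EtOH) then gives (2E,6E,10E)-13-(furan-3-yl)-2,6,10-trimethyltrideca-2,6,10-trienoic acid F6. Carboxylate-directed hydrogenation with Ru(OAc)2(BINAP)/H2 in MeOH (tiglic-acid type, ligand antipode chosen to give S) gives (2S,6E,10E)-13-(furan-3-yl)-2,6,10-trimethyltrideca-6,10-dienoic acid F7. LiAlH4 in Et2O returns 8.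

**Step 3 (Cu-catalysed coupling on the hydroxy acetate).** Risks are attack at the acetate carbonyl and γ-substitution in the presence of the magnesium alkoxide. The fallback sets out from 4 (with Grignard 6) and comes back at 7, coupling a halide first and oxidising last. Acetate 4 is methanolysed (K2CO3, MeOH) to (2E,6E)-farnesol F8. PBr3 (Et2O, −10 °C) gives (2E,6E)-farnesyl bromide F9. F9 couples with 6 (Li2CuCl4, THF, 0 °C) to give 3-[(3E,7E)-4,8,12-trimethyltrideca-3,7,11-trien-1-yl]furan F10. SeO2/t-BuOOH oxidation of the terminal isopropylidene of F10 then gives 7.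

## Further compounds

F1 | step 6 | (2S,6E,10E)-13-(furan-3-yl)-2,6,10-trimethyltrideca-6,10-dienal | O=C[C@@H](C)CCC/C(C)=C/CC/C(C)=C/CCc1ccoc1
F2 | step 6 | 5-[(2S,6E,10E)-13-(furan-3-yl)-1-hydroxy-2,6,10-trimethyltrideca-6,10-dien-1-yl]-4-methoxy-3-methylfuran-2(5H)-one | COC1=C(C)C(=O)OC1C(O)[C@@H](C)CCC/C(C)=C/CC/C(C)=C/CCc1ccoc1
F3 | step 6 | C20 methanesulfonate of F2 | COC1=C(C)C(=O)OC1C(OS(C)(=O)=O)[C@@H](C)CCC/C(C)=C/CC/C(C)=C/CCc1ccoc1
F4 | step 6 | (Z)-O-methylvariabilin | CC1=C(OC)/C(=C/[C@@H](C)CCC/C(C)=C/CC/C(C)=C/CCc2ccoc2)OC1=O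
F5 | step 4 | (2E,6E,10E)-13-(furan-3-yl)-2,6,10-trimethyltrideca-2,6,10-trienal | O=C/C(C)=C/CC/C(C)=C/CC/C(C)=C/CCc1ccoc1
F6 | step 4 | (2E,6E,10E)-13-(furan-3-yl)-2,6,10-trimethyltrideca-2,6,10-trienoic acid | OC(=O)/C(C)=C/CC/C(C)=C/CC/C(C)=C/CCc1ccoc1
F7 | step 4 | (2S,6E,10E)-13-(furan-3-yl)-2,6,10-trimethyltrideca-6,10-dienoic acid | OC(=O)[C@@H](C)CCC/C(C)=C/CC/C(C)=C/CCc1ccoc1
F8 | step 3 | (2E,6E)-farnesol | CC(C)=CCC/C(C)=C/CC/C(C)=C/CO
F9 | step 3 | (2E,6E)-farnesyl bromide | CC(C)=CCC/C(C)=C/CC/C(C)=C/CBr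
F10 | step 3 | 3-[(3E,7E)-4,8,12-trimethyltrideca-3,7,11-trien-1-yl]furan | CC(C)=CCC/C(C)=C/CC/C(C)=C/CCc1ccoc1
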